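The route rests on cutting ring B at its only alkene, C4=C5 (C4 bears the hydroxymethyl carbon C7, C5 is a CH), which lies between the carbinols C3 and C6 that flank the cis-fused oxirane C1–C2. Ring-closing metathesis makes this trisubstituted alkene and closes the six-membered ring in one operation without creating a stereocentre. Its precursor is an acyclic trisubstituted oxirane whose two cis arms are a silylated vinyl carbinol (C6) and a silylated 2-(silyloxymethyl)allyl carbinol (C3), with a free hydroxymethyl group on C1; C1, C2, C3 and C6 are set before by reagent control. The derived aldehyde is then joined to a ring-A dienyl iodide.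

Key step: step 13

Remark: locants are ring B C1–C6 (C1 quaternary oxirane carbon, C2 oxirane CH, C7 the CH2O on C4), side chain C1′ (carbinol on C1) to C5′, ring A C1″–C6″ (C1″ bears the chain, C5″ the hydroxyl); TBS = tert-butyldimethylsilyl, TES = triethylsilyl, PMB = 4-methoxybenzyl, PT = 1-phenyl-1H-tetrazol-5-yl.

Step 1
Reactants: 1 2-methylene-1,3-propanediol
Product: 2 2-[(TBS-oxy)methyl]prop-2-en-1-ol
Conditions: NaH (1.0 equiv), TBSCl (1.0 equiv), THF, 0 °C to rt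
Reagents that add atoms: tert-butyldimethylsilyl chloride, CC(C)(C)[Si](C)(C)Cl
Why: Monosilylation of a symmetric diol via its sparingly soluble monosodium alkoxide (O-silylation) should stop after one hydroxyl.

Step 2
Reactants: 2 2-[(TBS-oxy)methyl]prop-2-en-1-ol
Product: 3 2-[(TBS-oxy)methyl]prop-2-enal
Conditions: MnO2, CH2Cl2, rt
Reagents that add atoms: none
Why: Activated MnO2 oxidises the primary allylic alcohol to the enal (allylic oxidation) under neutral conditions that leave the silyl ether alone.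

Step 3
Reactants: 4 propargyl alcohol
Product: 5 4-methoxybenzyl propargyl ether
Conditions: NaH, PMBCl, Bu4NI (cat.), THF, 0 °C to rt
Reagents that add atoms: 4-methoxybenzyl chloride, COc1ccc(CCl)cc1
Why: Williamson etherification of the alkoxide, which forms in preference to the acetylide because O–H is far more acidic than the alkyne C–H.

Step 4
Reactants: 3 2-[(TBS-oxy)methyl]prop-2-enal; 5 4-methoxybenzyl propargyl ether
Product: 7 (3S)-6-(PMB-oxy)-2-[(TBS-oxy)methyl]hex-1-en-4-yn-3-ol, via alkynylzinc 6 (not isolated)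
Conditions: Me2Zn, (S,S)-ProPhenol (20 mol%), Ph3PO (40 mol%), toluene, 0 °C
Reagents that add atoms: none
Why: Zinc–ProPhenol-catalysed enantioselective alkynylation of an enal, a substrate class this catalyst handles: the dinuclear zinc complex binds aldehyde and alkynylzinc together and the ligand antipode is the one that delivers the alkyne to the Si face, which sets C3 as (S).

Step 5
Reactants: 7 (3S)-6-(PMB-oxy)-2-[(TBS-oxy)methyl]hex-1-en-4-yn-3-ol
Product: 9 (3S,4Z)-5-iodo-6-(PMB-oxy)-2-[(TBS-oxy)methyl]hexa-1,4-dien-3-ol, via cyclic alkenylalanate 8 (not isolated)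
Conditions: Red-Al, THF, 0 °C; then I2, THF, −78 °C
Reagents that add atoms: iodine, II
Why: Red-Al trans-hydroalumination of the propargylic alkoxide puts hydride on C2 and aluminium on C1 inside a five-membered alkoxyalanate, and iodinolysis with retention leaves iodine cis to the C3 carbinol, i.e. the (Z)-iodide; the cold quench forestalls β-elimination of the PMB ether.

Step 6
Reactants: 9 (3S,4Z)-5-iodo-6-(PMB-oxy)-2-[(TBS-oxy)methyl]hexa-1,4-dien-3-ol
Product: 10 (3S,4Z)-3-(TBS-oxy)-5-iodo-6-(PMB-oxy)-2-[(TBS-oxy)methyl]hexa-1,4-diene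
Conditions: TBSOTf, 2,6-lutidine, CH2Cl2, −78 °C
Reagents that add atoms: tert-butyldimethylsilyl triflate, CC(C)(C)[Si](C)(C)OS(=O)(=O)C(F)(F)F
Why: Silyl triflate silylation of the hindered secondary allylic alcohol, needed so that only one carbinol is free for the later oxidation.

Step 7
Reactants: 10 (3S,4Z)-3-(TBS-oxy)-5-iodo-6-(PMB-oxy)-2-[(TBS-oxy)methyl]hexa-1,4-diene; 11 acrolein
Product: 13 (4Z,6S)-6-(TBS-oxy)-4-[(PMB-oxy)methyl]-7-[(TBS-oxy)methyl]octa-1,4,7-trien-3-ol as a mixture of C3 epimers, via alkenyllithium 12 (not isolated)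
Conditions: t-BuLi (2.1 equiv), Et2O, −78 °C; then acrolein, −78 °C
Reagents that add atoms: none
Why: Iodine–lithium exchange with retention of alkene geometry followed by 1,2-addition to acrolein at −78 °C, where 1,4-silyl migration and β-elimination of the ether are slow; C6 forms without control and is corrected in steps 8 and 9.

Step 8
Reactants: 13 (4Z,6S)-6-(TBS-oxy)-4-[(PMB-oxy)methyl]-7-[(TBS-oxy)methyl]octa-1,4,7-trien-3-ol (C3 epimers)
Product: 14 (4Z,6S)-6-(TBS-oxy)-4-[(PMB-oxy)methyl]-7-[(TBS-oxy)methyl]octa-1,4,7-trien-3-one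
Conditions: MnO2, CH2Cl2, 0 °C to rt
Reagents that add atoms: none
Why: MnO2 oxidation of the doubly allylic alcohol converges both C6 epimers on one cross-conjugated dienone.

Step 9
Reactants: 14 (4Z,6S)-6-(TBS-oxy)-4-[(PMB-oxy)methyl]-7-[(TBS-oxy)methyl]octa-1,4,7-trien-3-one
Product: 15 (3S,4Z,6S)-6-(TBS-oxy)-4-[(PMB-oxy)methyl]-7-[(TBS-oxy)methyl]octa-1,4,7-trien-3-ol
Conditions: (R)-Me-CBS (0.3 equiv), catecholborane, toluene, −78 °C
Reagents that add atoms: none
Why: Corey–Bakshi–Shibata reduction: the carbonyl coordinates the oxazaborolidine anti to the larger, branched alkenyl group and hydride from the bound borane adds to the face that gives (6S) in ring-B locants, while catecholborane at −78 °C does not hydroborate the alkenes.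

Step 10
Reactants: 15 (3S,4Z,6S)-6-(TBS-oxy)-4-[(PMB-oxy)methyl]-7-[(TBS-oxy)methyl]octa-1,4,7-trien-3-ol
Product: 16 (3S,4Z,6S)-3,6-bis(TBS-oxy)-4-[(PMB-oxy)methyl]-7-[(TBS-oxy)methyl]octa-1,4,7-triene
Conditions: TBSOTf, 2,6-lutidine, CH2Cl2, −78 °C
Reagents that add atoms: tert-butyldimethylsilyl triflate, CC(C)(C)[Si](C)(C)OS(=O)(=O)C(F)(F)F
Why: Silyl triflate silylation caps the second carbinol so that the only hydroxyl left after the next step is the one that has to direct the epoxidation.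

Step 11
Reactants: 16 (3S,4Z,6S)-3,6-bis(TBS-oxy)-4-[(PMB-oxy)methyl]-7-[(TBS-oxy)methyl]octa-1,4,7-triene
Product: 17 (2Z,4S)-4-(TBS-oxy)-2-[(1S)-1-(TBS-oxy)prop-2-en-1-yl]-5-[(TBS-oxy)methyl]hexa-2,5-dien-1-ol
Conditions: DDQ, CH2Cl2/pH 7 buffer, 0 °C
Reagents that add atoms: none
Why: Oxidative PMB cleavage (DDQ) through the benzylic oxocarbenium ion frees the C1 hydroxymethyl group and leaves silyl ethers and alkenes untouched.

Step 12
Reactants: 17 (2Z,4S)-4-(TBS-oxy)-2-[(1S)-1-(TBS-oxy)prop-2-en-1-yl]-5-[(TBS-oxy)methyl]hexa-2,5-dien-1-ol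
Product: 18 {(2S,3S)-3-[(1R)-1-(TBS-oxy)-2-[(TBS-oxy)methyl]prop-2-en-1-yl]-2-[(1S)-1-(TBS-oxy)prop-2-en-1-yl]oxiran-2-yl}methanol
Conditions: Ti(OiPr)4 (20 mol%), L-(+)-DIPT (25 mol%), t-BuOOH, 4 Å MS, CH2Cl2, −20 °C
Reagents that add atoms: tert-butyl hydroperoxide, CC(C)(C)OO
Why: Sharpless asymmetric epoxidation of a primary (E)-2,3-disubstituted allylic alcohol: with L-(+)-DIPT the titanium-bound peroxide is delivered under reagent control to the face that gives the C1/C2 oxirane drawn, and only the alkene next to the free hydroxyl reacts.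

Step 13
Reactants: 18 {(2S,3S)-3-[(1R)-1-(TBS-oxy)-2-[(TBS-oxy)methyl]prop-2-en-1-yl]-2-[(1S)-1-(TBS-oxy)prop-2-en-1-yl]oxiran-2-yl}methanol
Product: 19 [(1S,2S,5R,6S)-2,5-bis(TBS-oxy)-4-[(TBS-oxy)methyl]-7-oxabicyclo[4.1.0]hept-3-en-1-yl]methanol
Conditions: Grubbs II (10 mol%), toluene (5 mM), 80 °C, argon sparge
Reagents that add atoms: none
Why: The ruthenium alkylidene first exchanges onto the monosubstituted vinyl group at C6, adds [2+2] to the 1,1-disubstituted alkene at C4 and the ruthenacyclobutane cycloreverts to the ring alkene, ethylene being lost on turnover. The closest known reaction type is ring-closing metathesis of polyoxygenated 1,7-dienes to conduritol- and carbasugar-type cyclohexenes. Ring B closes as a six-membered carbocycle by formation of its C4=C5 double bond, the oxirane becoming the cis ring fusion of a 7-oxabicyclo[4.1.0]heptene. No stereocentre is made; C3, C6 and C1/C2 come from steps 4, 9 and 12. The step needs cyclisation over oligomerisation and an untouched oxirane: the two alkene arms are cis on the oxirane and so held within reach, no third alkene is left after the epoxidation, the catalyst is neutral and the run is dilute.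

Step 14
Reactants: 19 [(1S,2S,5R,6S)-2,5-bis(TBS-oxy)-4-[(TBS-oxy)methyl]-7-oxabicyclo[4.1.0]hept-3-en-1-yl]methanol
Product: 20 (1S,2S,5R,6S)-2,5-bis(TBS-oxy)-4-[(TBS-oxy)methyl]-7-oxabicyclo[4.1.0]hept-3-ene-1-carbaldehyde
Conditions: Dess–Martin periodinane, pyridine, CH2Cl2, 0 °C to rt
Reagents that add atoms: none
Why: Dess–Martin oxidation of the primary alcohol to an aldehyde that cannot enolise because C1 is quaternary.

Step 15
Reactants: 21 geranyl acetate
Product: 22 (2E)-5-[(2R)-3,3-dimethyloxiran-2-yl]-3-methylpent-2-en-1-yl acetate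
Conditions: D-fructose-derived Shi ketone (30 mol%), Oxone, K2CO3, Bu4NHSO4, MeCN/dimethoxymethane/aq. buffer, 0 °C
Reagents that add atoms: Oxone (potassium peroxymonosulfate), [K+].[O-]S(=O)(=O)OO
Why: Shi epoxidation: the chiral dioxirane attacks the electron-rich 6,7-alkene (the 2,3-alkene is deactivated by the allylic acetate) through a spiro transition state and gives the (R)-epoxide, the source of C5″.

Step 16
Reactants: 22 (2E)-5-[(2R)-3,3-dimethyloxiran-2-yl]-3-methylpent-2-en-1-yl acetate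
Product: 23 [(1S,5R)-5-hydroxy-2,6,6-trimethylcyclohex-2-en-1-yl]methyl acetate
Conditions: ZrCl4 (1.1 equiv), CH2Cl2, −78 to 0 °C
Reagents that add atoms: none
Why: Lewis-acid-promoted epoxide–alkene (cation–olefin) cyclisation through a chair transition state: the epoxide C–O bond is kept as the equatorial C5″ hydroxyl, the (E)-alkene puts CH2OAc equatorial so that C1″ forms cis to it, and loss of a ring proton gives the trisubstituted alkene (the exocyclic isomer, if formed, is removed by chromatography).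

Step 17
Reactants: 23 [(1S,5R)-5-hydroxy-2,6,6-trimethylcyclohex-2-en-1-yl]methyl acetate
Product: 24 [(1S,5R)-5-hydroxy-2,6,6-trimethylcyclohex-2-en-1-yl]methanol
Conditions: K2CO3 (cat.), MeOH, rt
Reagents that add atoms: none
Why: Base-catalysed transesterification removes the acetate.

Step 18
Reactants: 24 [(1S,5R)-5-hydroxy-2,6,6-trimethylcyclohex-2-en-1-yl]methanol
Product: 25 5-({[(1S,5R)-5-hydroxy-2,6,6-trimethylcyclohex-2-en-1-yl]methyl}sulfanyl)-1-phenyl-1H-tetrazole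
Conditions: 1-phenyl-1H-tetrazole-5-thiol, PPh3, DIAD, THF, 0 °C to rt
Reagents that add atoms: 1-phenyl-1H-tetrazole-5-thiol, Sc1nnnn1-c1ccccc1
Why: Mitsunobu thioetherification takes place only at the primary alcohol, the secondary hydroxyl next to the quaternary carbon being too hindered.

Step 19
Reactants: 25 5-({[(1S,5R)-5-hydroxy-2,6,6-trimethylcyclohex-2-en-1-yl]methyl}sulfanyl)-1-phenyl-1H-tetrazole
Product: 26 5-({[(1S,5R)-5-hydroxy-2,6,6-trimethylcyclohex-2-en-1-yl]methyl}sulfonyl)-1-phenyl-1H-tetrazole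
Conditions: (NH4)6Mo7O24·4H2O (10 mol%), 30% H2O2, EtOH, 0 °C to rt
Reagents that add atoms: hydrogen peroxide, OO
Why: Molybdate-catalysed peroxide oxidation takes the sulfide to the sulfone faster than it epoxidises the trisubstituted alkene.

Step 20
Reactants: 26 5-({[(1S,5R)-5-hydroxy-2,6,6-trimethylcyclohex-2-en-1-yl]methyl}sulfonyl)-1-phenyl-1H-tetrazole
Product: 27 1-phenyl-5-({[(1S,5R)-2,6,6-trimethyl-5-(TES-oxy)cyclohex-2-en-1-yl]methyl}sulfonyl)-1H-tetrazole
Conditions: TESOTf, 2,6-lutidine, CH2Cl2, −78 to 0 °C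
Reagents that add atoms: triethylsilyl triflate, CC[Si](CC)(CC)OS(=O)(=O)C(F)(F)F
Why: Silyl triflate silylation protects the hindered secondary alcohol as a TES ether that is easy to remove at the end.

Step 21
Reactants: 4 propargyl alcohol
Product: 29 (Z)-3-iodo-2-methylprop-2-en-1-ol, via vinylmagnesium alkoxide 28 (not isolated)
Conditions: MeMgBr (2.5 equiv), CuI (10 mol%), THF, −10 °C to rt; then I2, −10 °C
Reagents that add atoms: methylmagnesium bromide, C[Mg]Br; iodine, II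
Why: Copper-catalysed anti-carbomagnesiation of the propargylic alkoxide puts methyl on C2 and magnesium on C3 in a five-membered chelate, and iodinolysis with retention gives the (Z)-iodo alcohol.

Step 22
Reactants: 29 (Z)-3-iodo-2-methylprop-2-en-1-ol
Product: 30 (Z)-3-iodo-2-methylprop-2-enal
Conditions: MnO2, CH2Cl2, rt, dark
Reagents that add atoms: none
Why: MnO2 allylic oxidation under neutral conditions gives the (Z)-enal, which is used at once to avoid Z/E isomerisation.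

Step 23
Reactants: 27 1-phenyl-5-({[(1S,5R)-2,6,6-trimethyl-5-(TES-oxy)cyclohex-2-en-1-yl]methyl}sulfonyl)-1H-tetrazole; 30 (Z)-3-iodo-2-methylprop-2-enal
Product: 32 (1Z,3E)-1-iodo-2-methyl-4-[(1S,5R)-2,6,6-trimethyl-5-(TES-oxy)cyclohex-2-en-1-yl]buta-1,3-diene, via sulfonyl carbanion 31 (not isolated)
Conditions: KHMDS, THF, −78 °C; then 30, −78 °C to rt
Reagents that add atoms: none
Why: Julia–Kocienski olefination: the metalated tetrazolyl sulfone adds to the aldehyde, Smiles rearrangement and loss of sulfur dioxide and tetrazololate give the C4′=C5′ alkene, expected to be E, and the (Z)-iodoalkene is carried through unchanged.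

Step 24
Reactants: 32 (1Z,3E)-1-iodo-2-methyl-4-[(1S,5R)-2,6,6-trimethyl-5-(TES-oxy)cyclohex-2-en-1-yl]buta-1,3-diene; 20 (1S,2S,5R,6S)-2,5-bis(TBS-oxy)-4-[(TBS-oxy)methyl]-7-oxabicyclo[4.1.0]hept-3-ene-1-carbaldehyde
Product: 34 (2Z,4E)-1-[(1S,2S,5R,6S)-2,5-bis(TBS-oxy)-4-[(TBS-oxy)methyl]-7-oxabicyclo[4.1.0]hept-3-en-1-yl]-3-methyl-5-[(1S,5R)-2,6,6-trimethyl-5-(TES-oxy)cyclohex-2-en-1-yl]penta-2,4-dien-1-ol as a mixture of C1 epimers, via dienyllithium 33 (not isolated)
Conditions: t-BuLi (2.0 equiv), Et2O, −78 °C; then 20, −78 °C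
Reagents that add atoms: none
Why: Iodine–lithium exchange with retention and 1,2-addition of the (Z)-dienyllithium to the non-enolisable aldehyde join the two halves; C1′ forms without reliable control and is set in steps 25 and 26.

Step 25
Reactants: 34 (2Z,4E)-dienol, C1′ epimers
Product: 35 (2Z,4E)-1-[(1S,2S,5R,6S)-2,5-bis(TBS-oxy)-4-[(TBS-oxy)methyl]-7-oxabicyclo[4.1.0]hept-3-en-1-yl]-3-methyl-5-[(1S,5R)-2,6,6-trimethyl-5-(TES-oxy)cyclohex-2-en-1-yl]penta-2,4-dien-1-one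
Conditions: Dess–Martin periodinane, pyridine, CH2Cl2, 0 °C
Reagents that add atoms: none
Why: Dess–Martin oxidation of the dienyl carbinol converges both C1′ epimers on the dienone under buffered, non-isomerising conditions.

Step 26
Reactants: 35 (2Z,4E)-dienone
Product: 36 (1S,2Z,4E)-1-[(1S,2S,5R,6S)-2,5-bis(TBS-oxy)-4-[(TBS-oxy)methyl]-7-oxabicyclo[4.1.0]hept-3-en-1-yl]-3-methyl-5-[(1S,5R)-2,6,6-trimethyl-5-(TES-oxy)cyclohex-2-en-1-yl]penta-2,4-dien-1-ol
Conditions: DIBAL-H, CH2Cl2, −78 °C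
Reagents that add atoms: none
Why: 1,2-Reduction of the enone by a non-chelating aluminium hydride under Felkin–Anh control: hydride should enter anti to the C1–O oxirane bond past C2–H while the dienyl group turns away from the C6 silyl ether, which gives (1′S).

Step 27
Reactants: 36 (1S,2Z,4E)-dienol, fully silylated
Product: 37 CNP0389279.1, (1R,2S,5R,6S)-4-(hydroxymethyl)-1-{(1S,2Z,4E)-1-hydroxy-5-[(1S,5R)-5-hydroxy-2,6,6-trimethylcyclohex-2-en-1-yl]-3-methylpenta-2,4-dien-1-yl}-7-oxabicyclo[4.1.0]hept-3-ene-2,5-diol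
Conditions: TBAF, AcOH (1:1), THF, 0 °C to rt
Reagents that add atoms: none
Why: Fluoride cleaves the three TBS ethers and the TES ether (Si–F bond formation), and acetic acid buffering keeps the alkoxides protonated so that the oxirane does not migrate.

Compound list
1 | 2-methylene-1,3-propanediol | C=C(CO)CO | starting material
2 | 2-[(TBS-oxy)methyl]prop-2-en-1-ol | C=C(CO)CO[Si](C)(C)C(C)(C)C | intermediate
3 | 2-[(TBS-oxy)methyl]prop-2-enal | C=C(C=O)CO[Si](C)(C)C(C)(C)C | intermediate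
4 | propargyl alcohol | C#CCO | starting material
5 | 4-methoxybenzyl propargyl ether | C#CCOCc1ccc(OC)cc1 | intermediate
6 | methyl[3-(PMB-oxy)prop-1-yn-1-yl]zinc (not isolated) | C[Zn]C#CCOCc1ccc(OC)cc1 | intermediate
7 | (3S)-6-(PMB-oxy)-2-[(TBS-oxy)methyl]hex-1-en-4-yn-3-ol | C=C(CO[Si](C)(C)C(C)(C)C)[C@@H](O)C#CCOCc1ccc(OC)cc1 | intermediate
8 | sodium cyclic alkoxy(alkenyl)alanate of 7, five-membered O–Al–C ring, two 2-methoxyethoxy groups on Al (not isolated) | C=C(CO[Si](C)(C)C(C)(C)C)[C@H]1O[Al-](OCCOC)(OCCOC)C(COCc2ccc(OC)cc2)=C1.[Na+] | intermediate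
9 | (3S,4Z)-5-iodo-6-(PMB-oxy)-2-[(TBS-oxy)methyl]hexa-1,4-dien-3-ol | C=C(CO[Si](C)(C)C(C)(C)C)[C@@H](O)/C=C(\I)COCc1ccc(OC)cc1 | intermediate
10 | (3S,4Z)-3-(TBS-oxy)-5-iodo-6-(PMB-oxy)-2-[(TBS-oxy)methyl]hexa-1,4-diene | C=C(CO[Si](C)(C)C(C)(C)C)[C@@H](O[Si](C)(C)C(C)(C)C)/C=C(\I)COCc1ccc(OC)cc1 | intermediate
11 | acrolein | C=CC=O | starting material
12 | alkenyllithium from 10, lithium in place of iodine with geometry retained (not isolated) | C=C(CO[Si](C)(C)C(C)(C)C)[C@@H](O[Si](C)(C)C(C)(C)C)/C=C(\[Li])COCc1ccc(OC)cc1 | intermediate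
13 | (4Z,6S)-6-(TBS-oxy)-4-[(PMB-oxy)methyl]-7-[(TBS-oxy)methyl]octa-1,4,7-trien-3-ol, C3 epimers | C=C(CO[Si](C)(C)C(C)(C)C)[C@@H](O[Si](C)(C)C(C)(C)C)/C=C(\C(O)C=C)COCc1ccc(OC)cc1 | intermediate
14 | (4Z,6S)-6-(TBS-oxy)-4-[(PMB-oxy)methyl]-7-[(TBS-oxy)methyl]octa-1,4,7-trien-3-one | C=C(CO[Si](C)(C)C(C)(C)C)[C@@H](O[Si](C)(C)C(C)(C)C)/C=C(\C(=O)C=C)COCc1ccc(OC)cc1 | intermediate
15 | (3S,4Z,6S)-6-(TBS-oxy)-4-[(PMB-oxy)methyl]-7-[(TBS-oxy)methyl]octa-1,4,7-trien-3-ol | C=C(CO[Si](C)(C)C(C)(C)C)[C@@H](O[Si](C)(C)C(C)(C)C)/C=C(\[C@@H](O)C=C)COCc1ccc(OC)cc1 | intermediate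
16 | (3S,4Z,6S)-3,6-bis(TBS-oxy)-4-[(PMB-oxy)methyl]-7-[(TBS-oxy)methyl]octa-1,4,7-triene | C=C(CO[Si](C)(C)C(C)(C)C)[C@@H](O[Si](C)(C)C(C)(C)C)/C=C(\[C@@H](O[Si](C)(C)C(C)(C)C)C=C)COCc1ccc(OC)cc1 | intermediate
17 | (2Z,4S)-4-(TBS-oxy)-2-[(1S)-1-(TBS-oxy)prop-2-en-1-yl]-5-[(TBS-oxy)methyl]hexa-2,5-dien-1-ol | C=C(CO[Si](C)(C)C(C)(C)C)[C@@H](O[Si](C)(C)C(C)(C)C)/C=C(\[C@@H](O[Si](C)(C)C(C)(C)C)C=C)CO | intermediate
18 | {(2S,3S)-3-[(1R)-1-(TBS-oxy)-2-[(TBS-oxy)methyl]prop-2-en-1-yl]-2-[(1S)-1-(TBS-oxy)prop-2-en-1-yl]oxiran-2-yl}methanol, alkenyl arms cis on the oxirane | OC[C@@]1(O[C@H]1[C@H](O[Si](C)(C)C(C)(C)C)C(=C)CO[Si](C)(C)C(C)(C)C)[C@@H](O[Si](C)(C)C(C)(C)C)C=C | intermediate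
19 | [(1S,2S,5R,6S)-2,5-bis(TBS-oxy)-4-[(TBS-oxy)methyl]-7-oxabicyclo[4.1.0]hept-3-en-1-yl]methanol | OC[C@]12O[C@H]1[C@H](O[Si](C)(C)C(C)(C)C)C(CO[Si](C)(C)C(C)(C)C)=C[C@@H]2O[Si](C)(C)C(C)(C)C | intermediate
20 | (1S,2S,5R,6S)-2,5-bis(TBS-oxy)-4-[(TBS-oxy)methyl]-7-oxabicyclo[4.1.0]hept-3-ene-1-carbaldehyde | O=C[C@]12O[C@H]1[C@H](O[Si](C)(C)C(C)(C)C)C(CO[Si](C)(C)C(C)(C)C)=C[C@@H]2O[Si](C)(C)C(C)(C)C | intermediate
21 | geranyl acetate | CC(C)=CCC/C(C)=C/COC(C)=O | starting material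
22 | (2E)-5-[(2R)-3,3-dimethyloxiran-2-yl]-3-methylpent-2-en-1-yl acetate | CC1(C)O[C@@H]1CC/C(C)=C/COC(C)=O | intermediate
23 | [(1S,5R)-5-hydroxy-2,6,6-trimethylcyclohex-2-en-1-yl]methyl acetate (hydroxyl cis to CH2OAc) | CC1=CC[C@@H](O)C(C)(C)[C@H]1COC(C)=O | intermediate
24 | [(1S,5R)-5-hydroxy-2,6,6-trimethylcyclohex-2-en-1-yl]methanol | CC1=CC[C@@H](O)C(C)(C)[C@H]1CO | intermediate
25 | 5-({[(1S,5R)-5-hydroxy-2,6,6-trimethylcyclohex-2-en-1-yl]methyl}sulfanyl)-1-phenyl-1H-tetrazole | CC1=CC[C@@H](O)C(C)(C)[C@H]1CSc1nnnn1-c1ccccc1 | intermediate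
26 | 5-({[(1S,5R)-5-hydroxy-2,6,6-trimethylcyclohex-2-en-1-yl]methyl}sulfonyl)-1-phenyl-1H-tetrazole | CC1=CC[C@@H](O)C(C)(C)[C@H]1CS(=O)(=O)c1nnnn1-c1ccccc1 | intermediate
27 | 1-phenyl-5-({[(1S,5R)-2,6,6-trimethyl-5-(TES-oxy)cyclohex-2-en-1-yl]methyl}sulfonyl)-1H-tetrazole | CC1=CC[C@@H](O[Si](CC)(CC)CC)C(C)(C)[C@H]1CS(=O)(=O)c1nnnn1-c1ccccc1 | intermediate
28 | bromomagnesium (Z)-3-(bromomagnesio)-2-methylprop-2-en-1-olate (not isolated) | Br[Mg]/C=C(/C)CO[Mg]Br | intermediate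
29 | (Z)-3-iodo-2-methylprop-2-en-1-ol | I/C=C(/C)CO | intermediate
30 | (Z)-3-iodo-2-methylprop-2-enal | I/C=C(/C)C=O | intermediate
31 | potassium salt of 27 metalated at the sulfonyl CH2 (not isolated) | CC1=CC[C@@H](O[Si](CC)(CC)CC)C(C)(C)[C@H]1[CH-]S(=O)(=O)c1nnnn1-c1ccccc1.[K+] | intermediate
32 | (1Z,3E)-1-iodo-2-methyl-4-[(1S,5R)-2,6,6-trimethyl-5-(TES-oxy)cyclohex-2-en-1-yl]buta-1,3-diene | CC1=CC[C@@H](O[Si](CC)(CC)CC)C(C)(C)[C@H]1/C=C/C(C)=C\I | intermediate
33 | dienyllithium from 32, lithium in place of iodine with geometry retained (not isolated) | CC1=CC[C@@H](O[Si](CC)(CC)CC)C(C)(C)[C@H]1/C=C/C(C)=C\[Li] | intermediate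
34 | (2Z,4E)-1-[(1S,2S,5R,6S)-2,5-bis(TBS-oxy)-4-[(TBS-oxy)methyl]-7-oxabicyclo[4.1.0]hept-3-en-1-yl]-3-methyl-5-[(1S,5R)-2,6,6-trimethyl-5-(TES-oxy)cyclohex-2-en-1-yl]penta-2,4-dien-1-ol, C1 epimers | CC1=CC[C@@H](O[Si](CC)(CC)CC)C(C)(C)[C@H]1/C=C/C(C)=C\C(O)[C@]12O[C@H]1[C@H](O[Si](C)(C)C(C)(C)C)C(CO[Si](C)(C)C(C)(C)C)=C[C@@H]2O[Si](C)(C)C(C)(C)C | intermediate
35 | (2Z,4E)-1-[(1S,2S,5R,6S)-2,5-bis(TBS-oxy)-4-[(TBS-oxy)methyl]-7-oxabicyclo[4.1.0]hept-3-en-1-yl]-3-methyl-5-[(1S,5R)-2,6,6-trimethyl-5-(TES-oxy)cyclohex-2-en-1-yl]penta-2,4-dien-1-one | CC1=CC[C@@H](O[Si](CC)(CC)CC)C(C)(C)[C@H]1/C=C/C(C)=C\C(=O)[C@]12O[C@H]1[C@H](O[Si](C)(C)C(C)(C)C)C(CO[Si](C)(C)C(C)(C)C)=C[C@@H]2O[Si](C)(C)C(C)(C)C | intermediate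
36 | (1S,2Z,4E)-1-[(1S,2S,5R,6S)-2,5-bis(TBS-oxy)-4-[(TBS-oxy)methyl]-7-oxabicyclo[4.1.0]hept-3-en-1-yl]-3-methyl-5-[(1S,5R)-2,6,6-trimethyl-5-(TES-oxy)cyclohex-2-en-1-yl]penta-2,4-dien-1-ol | CC1=CC[C@@H](O[Si](CC)(CC)CC)C(C)(C)[C@H]1/C=C/C(C)=C\[C@H](O)[C@]12O[C@H]1[C@H](O[Si](C)(C)C(C)(C)C)C(CO[Si](C)(C)C(C)(C)C)=C[C@@H]2O[Si](C)(C)C(C)(C)C | intermediate
37 | CNP0389279.1, (1R,2S,5R,6S)-4-(hydroxymethyl)-1-{(1S,2Z,4E)-1-hydroxy-5-[(1S,5R)-5-hydroxy-2,6,6-trimethylcyclohex-2-en-1-yl]-3-methylpenta-2,4-dien-1-yl}-7-oxabicyclo[4.1.0]hept-3-ene-2,5-diol | CC1=CC[C@@H](O)C(C)(C)[C@H]1/C=C/C(C)=C\[C@H](O)[C@]12O[C@H]1[C@H](O)C(CO)=C[C@@H]2O | target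

Total step count: 27
Longest linear sequence: 17 steps (steps 1, 2, 4–14 and 24–27, from 2-methylene-1,3-propanediol)

Steps most likely to fail

Step 13 (ring-closing metathesis). Loading of the carbene on the vinyl group and closure onto the 1,1-disubstituted alkene may be slowed by the two neighbouring silyl ethers, so that oligomerisation or alkene isomerisation takes over.

Step 26 (reduction at C1′). Hydride delivery through a conformer in which aluminium bridges the carbonyl and oxirane oxygens would favour the (1′R) alcohol, and the (Z)-dienone may isomerise or close to a 2H-pyran before it is reduced. The fallback sets C1′ in the carbon–carbon bond-forming event instead. It sets out from aldehyde 20 and iodide 32: a nickel/chromium-mediated Nozaki–Hiyama–Kishi coupling in the presence of a chiral sulfonamide ligand, chosen for addition to the aldehyde face that gives (1′S), comes back to the route at 36 and by-passes 34 and 35; it makes no new compound F0.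

Step 9 (Corey–Bakshi–Shibata reduction at C6). The catalyst may discriminate poorly between the vinyl and the branched alkenyl group, and the vinyl ketone 14 may be lost to conjugate addition or polymerisation. The fallback avoids the ketone by resolution. It sets out from the epimer mixture 13: lipase-catalysed acylation (Amano lipase PS, vinyl acetate) should, by the Kazlauskas rule, acylate the (R)-carbinol to the epimeric acetate F1 and leave the (S)-alcohol, which is separated and comes back to the route at 15.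

Further compounds
F0 | step 26 | none | none
F1 | step 9 | (3R,4Z,6S)-6-(TBS-oxy)-4-[(PMB-oxy)methyl]-7-[(TBS-oxy)methyl]octa-1,4,7-trien-3-yl acetate | C=C(CO[Si](C)(C)C(C)(C)C)[C@@H](O[Si](C)(C)C(C)(C)C)/C=C(\[C@H](OC(C)=O)C=C)COCc1ccc(OC)cc1
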